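**Plan**
- Retrosynthesis: the six O-benzyl groups and two temporary C–Br caps on ring A come off last in one hydrogenolysis. Ring C is then cut at C4–C3 and O1–C2, giving a ring A o-quinone methide and a (Z)-β-aroyloxystyrene. The enol ester C–O bond is cut to an arylalkyne and protected 4-O-methylgallic acid.
- Enabling feature: O1–C8a=C4a–C4, where ring A meets ring C, is the oxadiene of a phloroglucinol o-quinone methide, and C2–C3 with its cis aryl and acyloxy groups is a Z enol ester. The para oxygen of ring B makes C3 the nucleophilic carbon and C2 the cation-stabilising one; the target's own galloyl ester keeps the competing oxygen donor weak, so no late acylation is needed.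
- Forward: the ring A piece (3 steps) and the ring B/galloyl enol ester (4 steps) are made separately. Ring C and both stereocentres arise in one oxa-[4+2] cycloaddition, and one hydrogenolysis ends the route.
- Stereochemistry: 2,3-cis from the Z alkene (suprafacial addition); absolute (2R,3R) from the chiral Brønsted acid counter-anion.

Key step: step 8

Assumption: for an o-quinone methide without a substituent on the methide carbon the sense of induction of the chiral acid cannot be derived from existing models; the route is written for the catalyst enantiomer with which the (2R,3R) adduct predominates in a first screen.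
Assumption: methyl 3,5-dihydroxy-4-methoxybenzoate, 2,4,6-trihydroxybenzaldehyde and 3,4-bis(benzyloxy)benzaldehyde are taken as catalogue compounds.

**Route**

Step 1
Reactants: 1 2,4,6-trihydroxybenzaldehyde
Product: 2 2,4-bis(benzyloxy)-6-hydroxybenzaldehyde
Conditions: BnBr (2.05 equiv), K2CO3 (2.2 equiv), DMF, 0 °C → rt
Reagents that add atoms: benzyl bromide, BrCc1ccccc1
Why: Williamson etherification in which the 4-OH and one ortho-OH are alkylated, while the last ortho-OH, hydrogen-bonded to the formyl oxygen, is the least nucleophilic and should stay free with two equivalents of bromide.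

Step 2
Reactants: 2 2,4-bis(benzyloxy)-6-hydroxybenzaldehyde
Product: 3 2,4-bis(benzyloxy)-3,5-dibromo-6-hydroxybenzaldehyde
Conditions: NBS (2.1 equiv), MeCN/CH2Cl2, 0 °C → rt, dark
Reagents that add atoms: N-bromosuccinimide, O=C1CCC(=O)N1Br
Why: electrophilic aromatic bromination at the only two ring CH positions, each ortho or para to three oxygen donors, which installs the temporary caps that leave ring A fully substituted.

Step 3
Reactants: 3 2,4-bis(benzyloxy)-3,5-dibromo-6-hydroxybenzaldehyde
Product: 4 3,5-bis(benzyloxy)-2,4-dibromo-6-(hydroxymethyl)phenol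
Conditions: NaBH4 (1.0 equiv), THF/MeOH 4:1, 0 °C, 30 min; pH 7 phosphate buffer; used at once
Reagents that add atoms: none
Why: hydride reduction of the aldehyde to the salicyl alcohol, where short contact at 0 °C and a neutral quench should avoid ionisation of the benzylic alcohol and over-reduction.

Step 4
Reactants: 5 methyl 3,5-dihydroxy-4-methoxybenzoate
Product: 6 methyl 3,5-bis(benzyloxy)-4-methoxybenzoate
Conditions: BnBr (2.3 equiv), K2CO3 (3 equiv), DMF, 60 °C
Reagents that add atoms: benzyl bromide, BrCc1ccccc1
Why: Williamson etherification of the two equivalent phenols, with no selectivity issue.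

Step 5
Reactants: 6 methyl 3,5-bis(benzyloxy)-4-methoxybenzoate
Product: 7 3,5-bis(benzyloxy)-4-methoxybenzoic acid
Conditions: LiOH·H2O (4 equiv), THF/MeOH/H2O 3:1:1, 50 °C; then 1 M HCl to pH 2
Reagents that add atoms: lithium hydroxide, [Li+].[OH-]
Why: saponification of a methyl benzoate by acyl–oxygen cleavage, to which benzyl and methyl aryl ethers are inert.

Step 6
Reactants: 8 3,4-bis(benzyloxy)benzaldehyde
Product: 9 1,2-bis(benzyloxy)-4-ethynylbenzene
Conditions: dimethyl (1-diazo-2-oxopropyl)phosphonate (1.3 equiv), K2CO3 (2 equiv), MeOH/THF 1:1, 0 °C → rt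
Reagents that add atoms: dimethyl (1-diazo-2-oxopropyl)phosphonate (Ohira–Bestmann reagent), CC(=O)C(=[N+]=[N-])P(=O)(OC)OC
Why: Seyferth–Gilbert homologation in the Ohira–Bestmann variant, which converts an aryl aldehyde into the terminal alkyne under mild base that leaves benzyl ethers untouched.

Step 7
Reactants: 9 1,2-bis(benzyloxy)-4-ethynylbenzene; 7 3,5-bis(benzyloxy)-4-methoxybenzoic acid
Product: 10 (Z)-2-[3,4-bis(benzyloxy)phenyl]ethenyl 3,5-bis(benzyloxy)-4-methoxybenzoate
Conditions: Ru(η3-CH2C(CH3)CH2)2(Ph2P(CH2)4PPh2) (3 mol %), toluene, 65 °C, Ar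
Reagents that add atoms: none
Why: ruthenium-catalysed anti-Markovnikov hydro-oxycarbonylation of a terminal alkyne, in which the carboxylate adds to the α-carbon of a ruthenium vinylidene and protonolysis of the alkenyl–ruthenium bond should deliver the Z enol ester typical of bis(allyl)ruthenium diphosphine catalysts.

Step 8
Reactants: 4 3,5-bis(benzyloxy)-2,4-dibromo-6-(hydroxymethyl)phenol; 10 (Z)-2-[3,4-bis(benzyloxy)phenyl]ethenyl 3,5-bis(benzyloxy)-4-methoxybenzoate
Product: 12 (2R,3R)-5,7-bis(benzyloxy)-2-[3,4-bis(benzyloxy)phenyl]-6,8-dibromochroman-3-yl 3,5-bis(benzyloxy)-4-methoxybenzoate, via o-quinone methide 11 (not isolated)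
Conditions: 3,3'-bis(2,4,6-triisopropylphenyl)-1,1'-binaphthyl-2,2'-diyl N-(trifluoromethanesulfonyl)phosphoramide (5 mol %, the enantiomer that delivers (2R,3R)-12), 5 Å MS, toluene, −20 °C → rt; 4 (1.3 equiv) added over 6 h by syringe pump
Reagents that add atoms: none
Why: Proposed new method: the acid ionises the benzylic C–OH of 4 to the o-quinone methide 11, held as a hydrogen-bonded ion pair with the chiral phosphoramide anion, and the Z alkene of 10 adds across its CH2=C–C=O unit in an inverse-electron-demand oxa-Diels–Alder reaction, the acyloxy-bearing carbon bonding to CH2 and the benzylic carbon to oxygen. The closest known reaction types are the chiral N-triflylphosphoramide-catalysed [4+2] cycloaddition of in situ generated o-quinone methides with styrenes to 2-arylchromans and the confined-acid-catalysed hetero-Diels–Alder reactions of styrenes with unsubstituted CH2=X cationic heterodienes; new are the methide-unsubstituted phloroglucinol-type o-quinone methide and the β-acyloxystyrene partner. Ring C closes as a suprafacial [4π+2π] cycloaddition, asynchronous with the C3–C4 bond leading, which in the stepwise limit is a 6-exo-trig capture of the ring B benzylic cation by the ring A oxygen. The 2,3-cis relation of C2 and C3 is carried over from the Z geometry of 10, and the absolute configuration (2R,3R) is set by the alkene face that the 3,3'-aryl pocket of the catalyst leaves open to the bound methide. The step needs regioselectivity, secured by the para-benzyloxy group of ring B, which stabilises charge at C2 far better than the weakly donating aroyloxy group could at C3, and chemoselectivity against Friedel–Crafts attack of 11 on ring A, secured by the two bromine caps that leave ring A without a free position and make 11 more electrophilic. Slow addition of 4 keeps 11 dilute so that ion-pair collapse to 12 should outrun rotation in the cationic intermediate and isomerisation of 10.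

Step 9
Reactants: 12 (2R,3R)-5,7-bis(benzyloxy)-2-[3,4-bis(benzyloxy)phenyl]-6,8-dibromochroman-3-yl 3,5-bis(benzyloxy)-4-methoxybenzoate
Product: 13 epicatechin 3-O-(4-O-methylgallate)
Conditions: H2 (1 atm), Pd(OH)2/C, Et3N (2.2 equiv), THF/MeOH 1:1, rt; filtration, Sephadex LH-20
Reagents that add atoms: none
Why: heterogeneous hydrogenolysis should cleave the six benzyl aryl ethers and, with triethylamine as HBr acceptor, the two aryl C–Br bonds, while the ester, the aryl methyl ether and both stereocentres are untouched.

**Compound list**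
1 | 2,4,6-trihydroxybenzaldehyde | O=Cc1c(O)cc(O)cc1O | starting material
2 | 2,4-bis(benzyloxy)-6-hydroxybenzaldehyde | O=Cc1c(O)cc(OCc2ccccc2)cc1OCc1ccccc1 | intermediate
3 | 2,4-bis(benzyloxy)-3,5-dibromo-6-hydroxybenzaldehyde | O=Cc1c(O)c(Br)c(OCc2ccccc2)c(Br)c1OCc1ccccc1 | intermediate
4 | 3,5-bis(benzyloxy)-2,4-dibromo-6-(hydroxymethyl)phenol | OCc1c(O)c(Br)c(OCc2ccccc2)c(Br)c1OCc1ccccc1 | intermediate
5 | methyl 3,5-dihydroxy-4-methoxybenzoate | COC(=O)c1cc(O)c(OC)c(O)c1 | starting material
6 | methyl 3,5-bis(benzyloxy)-4-methoxybenzoate | COC(=O)c1cc(OCc2ccccc2)c(OC)c(OCc2ccccc2)c1 | intermediate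
7 | 3,5-bis(benzyloxy)-4-methoxybenzoic acid | COc1c(OCc2ccccc2)cc(C(=O)O)cc1OCc1ccccc1 | intermediate
8 | 3,4-bis(benzyloxy)benzaldehyde | O=Cc1ccc(OCc2ccccc2)c(OCc2ccccc2)c1 | starting material
9 | 1,2-bis(benzyloxy)-4-ethynylbenzene | C#Cc1ccc(OCc2ccccc2)c(OCc2ccccc2)c1 | intermediate
10 | (Z)-2-[3,4-bis(benzyloxy)phenyl]ethenyl 3,5-bis(benzyloxy)-4-methoxybenzoate | COc1c(OCc2ccccc2)cc(cc1OCc1ccccc1)C(=O)O/C=C\c1ccc(OCc2ccccc2)c(OCc2ccccc2)c1 | intermediate
11 | 3,5-bis(benzyloxy)-2,4-dibromo-6-methylidenecyclohexa-2,4-dien-1-one (o-quinone methide) | C=C1C(=O)C(Br)=C(OCc2ccccc2)C(Br)=C1OCc1ccccc1 | intermediate (not isolated)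
12 | (2R,3R)-5,7-bis(benzyloxy)-2-[3,4-bis(benzyloxy)phenyl]-6,8-dibromochroman-3-yl 3,5-bis(benzyloxy)-4-methoxybenzoate | COc1c(OCc2ccccc2)cc(cc1OCc1ccccc1)C(=O)O[C@@H]1Cc2c(OCc3ccccc3)c(Br)c(OCc3ccccc3)c(Br)c2O[C@@H]1c1ccc(OCc2ccccc2)c(OCc2ccccc2)c1 | intermediate
13 | epicatechin 3-O-(4-O-methylgallate), (2R,3R) | COc1c(O)cc(C(=O)O[C@@H]2Cc3c(O)cc(O)cc3O[C@@H]2c2ccc(O)c(O)c2)cc1O | target

**Count**
Total steps: 9. Longest linear sequence: 5 steps (1 → 2 → 3 → 4 → 12 → 13, or 5 → 6 → 7 → 10 → 12 → 13).

**Steps most likely to fail**

Step 8. The chiral anion may discriminate the alkene faces poorly because the methide carbon bears no substituent. The Z-to-cis transfer may also erode through a long-lived ring B benzylic cation (bond rotation, participation of the neighbouring aroyloxy group, or acid-mediated Z/E isomerisation of the dienophile), leading into the 2,3-trans series. The fallback gives up asymmetric catalysis for a neutral, concerted cycloaddition followed by resolution. It sets out from 4 and 10, which are heated without acid (o-xylene, 140 °C, sealed tube), so that 11 forms by thermal dehydration and adds stereospecifically to the Z alkene. This should give the racemic cis cycloadduct F1. Preparative chromatography on a chiral stationary phase (amylose tris(3,5-dimethylphenylcarbamate), supercritical CO2/2-propanol) separates the enantiomers, and the route is rejoined at 12.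

Step 9. The two doubly ortho-substituted C–Br bonds may be reduced incompletely, the benzylic O1–C2 bond may be opened by over-hydrogenolysis, and the amine may cause C2 epimerisation or acyl migration. The fallback separates the two reductive events. It sets out from 12, which undergoes homogeneous transfer hydrodebromination (Pd(OAc)2, 2-dicyclohexylphosphino-2',6'-dimethoxybiphenyl, HCO2H/Et3N, DMF, 60 °C) to the debrominated hexabenzyl ether F2. Base-free hydrogenolysis (H2, Pd(OH)2/C, THF/MeOH, rt) then removes the benzyl groups, and the route is rejoined at 13.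

Step 7. The Z geometry may erode, Markovnikov addition may compete, or the arylalkyne may dimerise on ruthenium. The fallback fixes the geometry at boron first. It sets out from 9, which undergoes rhodium-catalysed trans-hydroboration with pinacolborane ([RhCl(cod)]2, P(i-Pr)3, Et3N, cyclohexane, rt) to the (Z)-alkenylboronate F3. KHF2 in MeOH/H2O converts this into the potassium (Z)-alkenyltrifluoroborate F4. A copper-promoted oxidative C–O coupling of Chan–Lam type with acid 7 (CuBr, DMAP, 4 Å MS, O2, MeCN, 60 °C) should proceed with retention of geometry, and the route is rejoined at 10.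

**Further compounds**
F1 | step 8 | racemic cis cycloadduct (1:1 mixture of 12 and its (2S,3S) enantiomer) | COc1c(OCc2ccccc2)cc(cc1OCc1ccccc1)C(=O)O[C@@H]1Cc2c(OCc3ccccc3)c(Br)c(OCc3ccccc3)c(Br)c2O[C@@H]1c1ccc(OCc2ccccc2)c(OCc2ccccc2)c1.COc1c(OCc2ccccc2)cc(cc1OCc1ccccc1)C(=O)O[C@H]1Cc2c(OCc3ccccc3)c(Br)c(OCc3ccccc3)c(Br)c2O[C@H]1c1ccc(OCc2ccccc2)c(OCc2ccccc2)c1
F2 | step 9 | (2R,3R)-5,7-bis(benzyloxy)-2-[3,4-bis(benzyloxy)phenyl]chroman-3-yl 3,5-bis(benzyloxy)-4-methoxybenzoate | COc1c(OCc2ccccc2)cc(cc1OCc1ccccc1)C(=O)O[C@@H]1Cc2c(OCc3ccccc3)cc(OCc3ccccc3)cc2O[C@@H]1c1ccc(OCc2ccccc2)c(OCc2ccccc2)c1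
F3 | step 7 | 2-[(Z)-2-(3,4-bis(benzyloxy)phenyl)ethenyl]-4,4,5,5-tetramethyl-1,3,2-dioxaborolane | CC1(C)OB(OC1(C)C)/C=C\c1ccc(OCc2ccccc2)c(OCc2ccccc2)c1
F4 | step 7 | potassium (Z)-[2-(3,4-bis(benzyloxy)phenyl)ethenyl]trifluoroborate | [K+].F[B-](F)(F)/C=C\c1ccc(OCc2ccccc2)c(OCc2ccccc2)c1
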